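**Strategy.** The eleven-membered carbocycle (numbered from the carbinol carbon C1 through the Z olefin C2=C3) is closed between the allylic methylene C4 and the quaternary carbon C5. One of the two C5 methyl groups is carried as a nitrile, so that C5 becomes a tertiary nitrile-stabilised carbanion; this displaces a primary (Z)-allylic chloride at C4 in one intramolecular SN2 alkylation that forms the ring and the quaternary centre without touching either olefin geometry. The precursor is an open-chain (6E,10Z)-12-chlorododecadienenitrile bearing the silylated (R)-carbinol, assembled from two alkyne-derived trisubstituted olefins by Nozaki–Hiyama–Kishi coupling and CBS reduction. Afterwards the nitrile is reduced to methyl and the vanillate is attached.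

Key step: step 12

Remark on the chemistry: the nitrile-bearing (later formyl-bearing) carbon is carried as a mixture of both configurations from compound 9 to compound 21, because it ends as the achiral gem-dimethyl carbon; names and SMILES leave it undefined.

**Route**

Step 1
Reactants: 1 but-2-yn-1-ol
Product: 3 (2Z)-3-iodobut-2-en-1-ol, via sodium oxaaluminacycle 2 (not isolated)
Conditions: NaAlH2(OCH2CH2OMe)2, THF, 0 °C to rt; then I2, −78 °C to rt
Reagents that add atoms: iodine, I-I
Why: Alkoxide-directed trans-hydroalumination of the propargylic alcohol delivers hydride to C2 and places aluminium on C3 inside a five-membered oxaaluminacycle, so iododealumination with retention should give the (Z)-iodide with iodine cis to the CH2OH arm.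

Step 2
Reactants: 3 (2Z)-3-iodobut-2-en-1-ol
Product: 4 tert-butyl{[(2Z)-3-iodobut-2-en-1-yl]oxy}dimethylsilane
Conditions: TBSCl, imidazole, CH2Cl2, 0 °C to rt
Reagents that add atoms: tert-butyldimethylsilyl chloride, CC(C)(C)[Si](C)(C)Cl
Why: Standard silyl ether formation masks the primary hydroxyl for the chromium, oxidation and borane steps that follow.

Step 3
Reactants: 5 5-chloropent-1-yne
Product: 8 (3E)-7-chloro-4-methylhept-3-en-1-ol, via alkenyldimethylalane 6 (not isolated), via lithium alkenylalanate 7 (not isolated)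
Conditions: AlMe3, Cp2ZrCl2 (0.2 equiv), CH2Cl2, 0 °C to rt; n-BuLi, hexane/THF, −78 °C; ethylene oxide, −78 °C to rt; aqueous work-up
Reagents that add atoms: trimethylaluminium, C[Al](C)C; ethylene oxide, C1CO1
Why: Zirconium-catalysed Negishi carboalumination adds methyl and aluminium syn across the terminal alkyne with aluminium on the terminal carbon, and the derived lithium alanate opens ethylene oxide with retention, which fixes the (E)-trisubstituted olefin.

Step 4
Reactants: 8 (3E)-7-chloro-4-methylhept-3-en-1-ol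
Product: 9 (6E)-9-hydroxy-2,6-dimethylnon-6-enenitrile
Conditions: EtCN (2.5 equiv), LiN(i-Pr)2 (2.5 equiv), THF, −78 °C; then 8, NaI (cat.), DMPU, −78 °C to rt
Reagents that add atoms: propionitrile, CCC#N
Why: SN2 alkylation of α-lithiated propionitrile by the primary chloride (iodide-assisted, the hydroxyl being carried as its lithium alkoxide) installs the α-methyl nitrile, whose new stereocentre forms as a racemate and is removed later.

Step 5
Reactants: 9 (6E)-9-hydroxy-2,6-dimethylnon-6-enenitrile
Product: 10 (6E)-2,6-dimethyl-9-oxonon-6-enenitrile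
Conditions: Dess–Martin periodinane, NaHCO3, CH2Cl2, 0 °C to rt; used without storage
Reagents that add atoms: none
Why: Buffered Dess–Martin oxidation should give the β,γ-unsaturated aldehyde without migration of the olefin into conjugation.

Step 6
Reactants: 10 (6E)-2,6-dimethyl-9-oxonon-6-enenitrile; 4 tert-butyl{[(2Z)-3-iodobut-2-en-1-yl]oxy}dimethylsilane
Product: 11 (6E,10Z)-12-[(tert-butyldimethylsilyl)oxy]-9-hydroxy-2,6,10-trimethyldodeca-6,10-dienenitrile
Conditions: CrCl2 (4 equiv), NiCl2 (cat.), DMSO, rt
Reagents that add atoms: none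
Why: In the Nozaki–Hiyama–Kishi coupling the alkenyl iodide adds oxidatively to zerovalent nickel and is passed to trivalent chromium, and the non-basic alkenylchromium adds to the enolisable aldehyde with retention of the Z geometry and tolerance of the nitrile; the carbinol centre forms without control and is erased in step 7.

Step 7
Reactants: 11 (6E,10Z)-12-[(tert-butyldimethylsilyl)oxy]-9-hydroxy-2,6,10-trimethyldodeca-6,10-dienenitrile
Product: 12 (6E,10Z)-12-[(tert-butyldimethylsilyl)oxy]-2,6,10-trimethyl-9-oxododeca-6,10-dienenitrile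
Conditions: Dess–Martin periodinane, NaHCO3, CH2Cl2, 0 °C
Reagents that add atoms: none
Why: Dess–Martin oxidation of the secondary allylic alcohol should give the (Z)-enone under neutral conditions that isomerise neither olefin.

Step 8
Reactants: 12 (6E,10Z)-12-[(tert-butyldimethylsilyl)oxy]-2,6,10-trimethyl-9-oxododeca-6,10-dienenitrile
Product: 13 (6E,9R,10Z)-12-[(tert-butyldimethylsilyl)oxy]-9-hydroxy-2,6,10-trimethyldodeca-6,10-dienenitrile
Conditions: (S)-2-methyl-CBS-oxazaborolidine (0.2 equiv), catecholborane, toluene, −78 °C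
Reagents that add atoms: none
Why: In the Corey–Bakshi–Shibata reduction the ketone binds to the catalyst boron anti to the larger α-methylalkenyl group and hydride is delivered to the Si face, which should set the (R)-carbinol, as acetophenone gives the (R)-alcohol with the same catalyst.

Step 9
Reactants: 13 (6E,9R,10Z)-12-[(tert-butyldimethylsilyl)oxy]-9-hydroxy-2,6,10-trimethyldodeca-6,10-dienenitrile
Product: 14 (6E,9R,10Z)-9,12-bis[(tert-butyldimethylsilyl)oxy]-2,6,10-trimethyldodeca-6,10-dienenitrile
Conditions: TBSOTf, 2,6-lutidine, CH2Cl2, −78 to 0 °C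
Reagents that add atoms: tert-butyldimethylsilyl triflate, CC(C)(C)[Si](C)(C)OS(=O)(=O)C(F)(F)F
Why: Silylation of the hindered secondary alcohol on oxygen leaves the C–O bond and the (R) configuration untouched and blocks cyclisation of the oxygen onto the later allylic chloride.

Step 10
Reactants: 14 (6E,9R,10Z)-9,12-bis[(tert-butyldimethylsilyl)oxy]-2,6,10-trimethyldodeca-6,10-dienenitrile
Product: 15 (6E,9R,10Z)-9-[(tert-butyldimethylsilyl)oxy]-12-hydroxy-2,6,10-trimethyldodeca-6,10-dienenitrile
Conditions: camphorsulfonic acid (cat.), MeOH/CH2Cl2, 0 °C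
Reagents that add atoms: none
Why: Acid-catalysed methanolysis cleaves the unhindered primary silyl ether much faster than the secondary one flanked by the trisubstituted olefin (selective desilylation).

Step 11
Reactants: 15 (6E,9R,10Z)-9-[(tert-butyldimethylsilyl)oxy]-12-hydroxy-2,6,10-trimethyldodeca-6,10-dienenitrile
Product: 16 (6E,9R,10Z)-9-[(tert-butyldimethylsilyl)oxy]-12-chloro-2,6,10-trimethyldodeca-6,10-dienenitrile
Conditions: PPh3, hexachloroacetone, CH2Cl2, 0 °C
Reagents that add atoms: hexachloroacetone, ClC(Cl)(Cl)C(=O)C(Cl)(Cl)Cl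
Why: Appel-type chlorination through the alkoxyphosphonium ion substitutes the primary allylic carbon by SN2 without allylic transposition or loss of the Z geometry.

Step 12
Reactants: 16 (6E,9R,10Z)-9-[(tert-butyldimethylsilyl)oxy]-12-chloro-2,6,10-trimethyldodeca-6,10-dienenitrile
Product: 18 (3Z,5R,7E)-5-[(tert-butyldimethylsilyl)oxy]-1,4,8-trimethylcycloundeca-3,7-diene-1-carbonitrile, via lithium keteniminate 17 (not isolated)
Conditions: LiN(i-Pr)2 (1.3 equiv), THF, −20 °C, syringe-pump addition of 16 to a final concentration of about 1 mM, then to 0 °C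
Reagents that add atoms: none
Why: LiN(i-Pr)2 removes the single α-hydrogen of the nitrile to give the N-lithiated keteniminate 17, whose carbon terminus displaces the primary allylic chloride in an intramolecular SN2 reaction. The closest known reaction type is the nitrile-anion cyclisation, the intramolecular alkylation of α-metalated nitriles, which with protected cyanohydrin anions and allylic halides is an established closure of ten- to sixteen-membered terpenoid carbocycles. The eleven-membered ring closes in the 11-exo-tet mode. The new quaternary stereocentre forms without facial control as both epimers, which is harmless because later reduction of the nitrile to methyl makes this carbon achiral, and the (R)-carbinol centre is not involved. The step needs ring closure over oligomerisation, C- over N-alkylation and SN2 over SN2′ attack with both olefin geometries kept; slow addition at high dilution, the carbon-centred reactivity of the keteniminate, the fully substituted distal allyl terminus and the absence of any π-allyl intermediate should secure these.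

Step 13
Reactants: 18 (3Z,5R,7E)-5-[(tert-butyldimethylsilyl)oxy]-1,4,8-trimethylcycloundeca-3,7-diene-1-carbonitrile
Product: 20 (3Z,5R,7E)-5-[(tert-butyldimethylsilyl)oxy]-1,4,8-trimethylcycloundeca-3,7-diene-1-carbaldehyde, via N-aluminated aldimine 19 (not isolated)
Conditions: i-Bu2AlH, toluene, −78 to 0 °C; then aqueous tartaric acid, rt
Reagents that add atoms: water, O
Why: A single hydride transfer from i-Bu2AlH to the nitrile stops at the N-aluminated aldimine, which is hydrolysed on work-up to the aldehyde (partial reduction of a nitrile).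

Step 14
Reactants: 20 (3Z,5R,7E)-5-[(tert-butyldimethylsilyl)oxy]-1,4,8-trimethylcycloundeca-3,7-diene-1-carbaldehyde
Product: 22 tert-butyldimethyl{[(1R,2Z,9E)-2,5,5,9-tetramethylcycloundeca-2,9-dien-1-yl]oxy}silane, via tosylhydrazone 21 (not isolated)
Conditions: TsNHNH2, EtOH, 50 °C; concentrate; catecholborane, CHCl3, 0 °C to rt; then NaOAc·3H2O, reflux
Reagents that add atoms: none
Why: Tosylhydrazone deoxygenation (a mild Wolff–Kishner variant) adds hydride to the C=N bond and then loses sulfinate and N2 from the diazene, which should turn CHO into CH3; the quaternary α-carbon has no hydrogen for olefin-forming side paths and becomes the achiral gem-dimethyl carbon.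

Step 15
Reactants: 22 tert-butyldimethyl{[(1R,2Z,9E)-2,5,5,9-tetramethylcycloundeca-2,9-dien-1-yl]oxy}silane
Product: 23 (1R,2Z,9E)-2,5,5,9-tetramethylcycloundeca-2,9-dien-1-ol
Conditions: Bu4NF, THF, rt to 40 °C
Reagents that add atoms: none
Why: Fluoride-induced desilylation cleaves only the Si–O bond, so the carbinol keeps its (R) configuration.

Step 16
Reactants: 23 (1R,2Z,9E)-2,5,5,9-tetramethylcycloundeca-2,9-dien-1-ol; 24 4-acetoxy-3-methoxybenzoic acid
Product: 25 (1R,2Z,9E)-2,5,5,9-tetramethylcycloundeca-2,9-dien-1-yl 4-acetoxy-3-methoxybenzoate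
Conditions: DCC, DMAP (cat.), CH2Cl2, 0 °C to rt
Reagents that add atoms: none
Why: Steglich esterification acylates the carbinol oxygen through the DMAP-activated acyl donor, so the C–O bond and the (R) configuration are retained.

Step 17
Reactants: 25 (1R,2Z,9E)-2,5,5,9-tetramethylcycloundeca-2,9-dien-1-yl 4-acetoxy-3-methoxybenzoate
Product: 26 (1R,2Z,9E)-2,5,5,9-tetramethylcycloundeca-2,9-dien-1-yl 4-hydroxy-3-methoxybenzoate
Conditions: pyrrolidine, CH2Cl2, 0 °C to rt
Reagents that add atoms: none
Why: Aminolysis of the activated aryl acetate is much faster than attack on the hindered, electron-rich secondary alkyl aroate, so selective deacetylation should free the phenol.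

**Compound list**

1 | but-2-yn-1-ol | CC#CCO | starting material
2 | sodium 2,2-bis(2-methoxyethoxy)-3-methyl-2,5-dihydro-1,2-oxaaluminol-2-uide | CC1=CCO[Al-]1(OCCOC)OCCOC.[Na+] | intermediate (not isolated)
3 | (2Z)-3-iodobut-2-en-1-ol | C/C(I)=C/CO | intermediate
4 | tert-butyl{[(2Z)-3-iodobut-2-en-1-yl]oxy}dimethylsilane | C/C(I)=C/CO[Si](C)(C)C(C)(C)C | intermediate
5 | 5-chloropent-1-yne | C#CCCCCl | starting material
6 | [(1E)-5-chloro-2-methylpent-1-en-1-yl]dimethylalane | C[Al](C)/C=C(\C)CCCCl | intermediate (not isolated)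
7 | lithium butyl[(1E)-5-chloro-2-methylpent-1-en-1-yl]dimethylalanate | CCCC[Al-](C)(C)/C=C(\C)CCCCl.[Li+] | intermediate (not isolated)
8 | (3E)-7-chloro-4-methylhept-3-en-1-ol | OCC/C=C(\C)CCCCl | intermediate
9 | (6E)-9-hydroxy-2,6-dimethylnon-6-enenitrile | OCC/C=C(\C)CCCC(C)C#N | intermediate
10 | (6E)-2,6-dimethyl-9-oxonon-6-enenitrile | O=CC/C=C(\C)CCCC(C)C#N | intermediate
11 | (6E,10Z)-12-[(tert-butyldimethylsilyl)oxy]-9-hydroxy-2,6,10-trimethyldodeca-6,10-dienenitrile | N#CC(C)CCC/C(C)=C/CC(O)/C(C)=C\CO[Si](C)(C)C(C)(C)C | intermediate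
12 | (6E,10Z)-12-[(tert-butyldimethylsilyl)oxy]-2,6,10-trimethyl-9-oxododeca-6,10-dienenitrile | N#CC(C)CCC/C(C)=C/CC(=O)/C(C)=C\CO[Si](C)(C)C(C)(C)C | intermediate
13 | (6E,9R,10Z)-12-[(tert-butyldimethylsilyl)oxy]-9-hydroxy-2,6,10-trimethyldodeca-6,10-dienenitrile | N#CC(C)CCC/C(C)=C/C[C@@H](O)/C(C)=C\CO[Si](C)(C)C(C)(C)C | intermediate
14 | (6E,9R,10Z)-9,12-bis[(tert-butyldimethylsilyl)oxy]-2,6,10-trimethyldodeca-6,10-dienenitrile | N#CC(C)CCC/C(C)=C/C[C@@H](O[Si](C)(C)C(C)(C)C)/C(C)=C\CO[Si](C)(C)C(C)(C)C | intermediate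
15 | (6E,9R,10Z)-9-[(tert-butyldimethylsilyl)oxy]-12-hydroxy-2,6,10-trimethyldodeca-6,10-dienenitrile | N#CC(C)CCC/C(C)=C/C[C@@H](O[Si](C)(C)C(C)(C)C)/C(C)=C\CO | intermediate
16 | (6E,9R,10Z)-9-[(tert-butyldimethylsilyl)oxy]-12-chloro-2,6,10-trimethyldodeca-6,10-dienenitrile | N#CC(C)CCC/C(C)=C/C[C@@H](O[Si](C)(C)C(C)(C)C)/C(C)=C\CCl | intermediate
17 | N-lithio keteniminate of 16 | [Li+].[N-]=C=C(C)CCC/C(C)=C/C[C@@H](O[Si](C)(C)C(C)(C)C)/C(C)=C\CCl | intermediate (not isolated)
18 | (3Z,5R,7E)-5-[(tert-butyldimethylsilyl)oxy]-1,4,8-trimethylcycloundeca-3,7-diene-1-carbonitrile | N#CC1(C)CCC/C(C)=C/C[C@@H](O[Si](C)(C)C(C)(C)C)/C(C)=C\C1 | intermediate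
19 | N-(diisobutylalumanyl) aldimine of 18 | CC(C)C[Al](CC(C)C)N=CC1(C)CCC/C(C)=C/C[C@@H](O[Si](C)(C)C(C)(C)C)/C(C)=C\C1 | intermediate (not isolated)
20 | (3Z,5R,7E)-5-[(tert-butyldimethylsilyl)oxy]-1,4,8-trimethylcycloundeca-3,7-diene-1-carbaldehyde | O=CC1(C)CCC/C(C)=C/C[C@@H](O[Si](C)(C)C(C)(C)C)/C(C)=C\C1 | intermediate
21 | 4-methylbenzenesulfonohydrazone of 20 | Cc1ccc(cc1)S(=O)(=O)NN=CC2(C)CCC/C(C)=C/C[C@@H](O[Si](C)(C)C(C)(C)C)/C(C)=C\C2 | intermediate (not isolated)
22 | tert-butyldimethyl{[(1R,2Z,9E)-2,5,5,9-tetramethylcycloundeca-2,9-dien-1-yl]oxy}silane | CC1(C)CCC/C(C)=C/C[C@@H](O[Si](C)(C)C(C)(C)C)/C(C)=C\C1 | intermediate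
23 | (1R,2Z,9E)-2,5,5,9-tetramethylcycloundeca-2,9-dien-1-ol | CC1(C)CCC/C(C)=C/C[C@@H](O)/C(C)=C\C1 | intermediate
24 | 4-acetoxy-3-methoxybenzoic acid | COc1cc(ccc1OC(C)=O)C(=O)O | starting material
25 | (1R,2Z,9E)-2,5,5,9-tetramethylcycloundeca-2,9-dien-1-yl 4-acetoxy-3-methoxybenzoate | COc1cc(C(=O)O[C@@H]2C/C=C(\C)CCCC(C)(C)C/C=C\2C)ccc1OC(C)=O | intermediate
26 | (1R,2Z,9E)-2,5,5,9-tetramethylcycloundeca-2,9-dien-1-yl 4-hydroxy-3-methoxybenzoate | COc1cc(C(=O)O[C@@H]2C/C=C(\C)CCCC(C)(C)C/C=C\2C)ccc1O | target

**Step count.** Total: 17 steps. Longest linear sequence: 15 steps (steps 3 to 17, from 5).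

**Steps most likely to fail**

Step 12. The risk is that intermolecular alkylation (oligomerisation) outruns closure of the strained eleven-membered ring, or that the amide base consumes the allylic chloride. The fallback replaces the SN2 closure by a π-allylpalladium template that forms the same bond. Setting out from 15, i-Bu2AlH reduction of the nitrile and hydrolysis would give the hydroxy aldehyde (6E,9R,10Z)-9-[(tert-butyldimethylsilyl)oxy]-12-hydroxy-2,6,10-trimethyldodeca-6,10-dienal F1. ClCO2Me and pyridine would convert it into (2Z,4R,6E)-4-[(tert-butyldimethylsilyl)oxy]-3,7,11-trimethyl-12-oxododeca-2,6-dien-1-yl methyl carbonate F2. TBSOTf and Et3N would then give the silyl enol ether (2Z,4R,6E)-4,12-bis[(tert-butyldimethylsilyl)oxy]-3,7,11-trimethyldodeca-2,6,11-trien-1-yl methyl carbonate F3. With Pd2(dba)3 and 1,1'-bis(diphenylphosphino)ferrocene in THF at 65 °C under slow addition, zerovalent palladium should ionise the carbonate to a π-allylpalladium complex; the liberated methoxide unmasks the aldehyde enolate, which is allylated on carbon at the CH2 terminus (Tsuji-type allylation of silyl enol ethers by allyl carbonates). This returns to the route at 20.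

Step 3. The risk is sluggish or unselective transfer of the alkenyl group from the alanate to ethylene oxide, with competing butyl or methyl transfer. The fallback uses cross-coupling in place of epoxide opening. Setting out from 5, the same carboalumination quenched with iodine would give (1E)-5-chloro-1-iodo-2-methylpent-1-ene F4. Pd(PPh3)4-catalysed coupling with the Reformatsky reagent BrZnCH2CO2Et in THF/DMPU should give, with retention of geometry, ethyl (3E)-7-chloro-4-methylhept-3-enoate F5. Reduction of the ester with i-Bu2AlH returns to the route at 8.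

Step 14. The risk is incomplete hydride transfer to the congested neopentyl hydrazone, or partial loss of the silyl ether during the borane and acetate treatment. The fallback is a stepwise deoxygenation through a sulfonate. Setting out from 20, NaBH4 in MeOH would give [(3Z,5R,7E)-5-[(tert-butyldimethylsilyl)oxy]-1,4,8-trimethylcycloundeca-3,7-dien-1-yl]methanol F6. MsCl and Et3N would give its methanesulfonate [(3Z,5R,7E)-5-[(tert-butyldimethylsilyl)oxy]-1,4,8-trimethylcycloundeca-3,7-dien-1-yl]methyl methanesulfonate F7. LiEt3BH in THF at reflux should displace the sulfonate by hydride and return to the route at 22.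

Further compounds
F1 | step 12 | (6E,9R,10Z)-9-[(tert-butyldimethylsilyl)oxy]-12-hydroxy-2,6,10-trimethyldodeca-6,10-dienal | O=CC(C)CCC/C(C)=C/C[C@@H](O[Si](C)(C)C(C)(C)C)/C(C)=C\CO
F2 | step 12 | (2Z,4R,6E)-4-[(tert-butyldimethylsilyl)oxy]-3,7,11-trimethyl-12-oxododeca-2,6-dien-1-yl methyl carbonate | O=CC(C)CCC/C(C)=C/C[C@@H](O[Si](C)(C)C(C)(C)C)/C(C)=C\COC(=O)OC
F3 | step 12 | (2Z,4R,6E)-4,12-bis[(tert-butyldimethylsilyl)oxy]-3,7,11-trimethyldodeca-2,6,11-trien-1-yl methyl carbonate | CC(=CO[Si](C)(C)C(C)(C)C)CCC/C(C)=C/C[C@@H](O[Si](C)(C)C(C)(C)C)/C(C)=C\COC(=O)OC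
F4 | step 3 | (1E)-5-chloro-1-iodo-2-methylpent-1-ene | I/C=C(\C)CCCCl
F5 | step 3 | ethyl (3E)-7-chloro-4-methylhept-3-enoate | CCOC(=O)C/C=C(\C)CCCCl
F6 | step 14 | [(3Z,5R,7E)-5-[(tert-butyldimethylsilyl)oxy]-1,4,8-trimethylcycloundeca-3,7-dien-1-yl]methanol | OCC1(C)CCC/C(C)=C/C[C@@H](O[Si](C)(C)C(C)(C)C)/C(C)=C\C1
F7 | step 14 | [(3Z,5R,7E)-5-[(tert-butyldimethylsilyl)oxy]-1,4,8-trimethylcycloundeca-3,7-dien-1-yl]methyl methanesulfonate | CS(=O)(=O)OCC1(C)CCC/C(C)=C/C[C@@H](O[Si](C)(C)C(C)(C)C)/C(C)=C\C1
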